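**Strategy.** Everything rests on the C3–C4 bond of the heptadecan-2-ol chain (C1 benzylic, C2 carbinol). The key step exploits the O–C2–C3 unit: C2, its oxygen and the C3 methylene are carried as the oxirane ring of (S)-2-[3,5-bis(benzyloxy)benzyl]oxirane, and a copper-catalysed tetradecyl Grignard opens it at the unsubstituted ring carbon C3. One operation joins the C14 tail to the aryl-C3 head by a C(sp3)–C(sp3) bond, unveils the C2 hydroxyl and leaves the stereocentre, bought with (S)-epichlorohydrin, untouched. The epoxide comes in two steps from an aryl Grignard and epichlorohydrin; hydrogenolysis of the benzyl ethers ends the route.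

Key step: step 3

Assumption: the target is the (R)-alcohol (CIP order OH > CH2Ar > CH2-alkyl > H), and 1,3-bis(benzyloxy)-5-bromobenzene, (S)-epichlorohydrin and 1-bromotetradecane are taken as catalogue compounds.

**Step 1**
Reactants: 1 1,3-bis(benzyloxy)-5-bromobenzene; 2 (S)-epichlorohydrin
Product: 4 (S)-1-[3,5-bis(benzyloxy)phenyl]-3-chloropropan-2-ol, via 3,5-bis(benzyloxy)phenylmagnesium bromide 3 (not isolated)
Conditions: Mg, cat. I2, THF, reflux; then 2, CuI (10 mol%), THF, −40 → 0 °C; aq NH4Cl
Reagents that add atoms: none
Why: Grignard formation followed by copper-catalysed SN2 opening of the epoxide at its unsubstituted ring carbon, which should outpace displacement of chloride; the carbinol centre comes unchanged from (S)-epichlorohydrin because no bond to it is broken.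

**Step 2**
Reactants: 4 (S)-1-[3,5-bis(benzyloxy)phenyl]-3-chloropropan-2-ol
Product: 5 (S)-2-[3,5-bis(benzyloxy)benzyl]oxirane
Conditions: powdered NaOH, Et2O, rt
Reagents that add atoms: none
Why: Intramolecular Williamson etherification (3-exo-tet) of the alkoxide onto the CH2Cl carbon closes the oxirane; the C–O bond at the stereocentre is not broken, so the configuration is retained.

**Step 3**
Reactants: 5 (S)-2-[3,5-bis(benzyloxy)benzyl]oxirane; 6 1-bromotetradecane
Product: 8 (R)-1-[3,5-bis(benzyloxy)phenyl]heptadecan-2-ol, via tetradecylmagnesium bromide 7 (not isolated)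
Conditions: 6, Mg, THF, 40 °C; then slow addition to 5, CuI (10 mol%), THF, −40 → −10 °C; aq NH4Cl
Reagents that add atoms: none
Why: Transmetallation of tetradecylmagnesium bromide to copper gives an alkylcuprate that attacks the oxirane in an SN2 manner at the unsubstituted ring carbon (the future C3), forming the C3–C4 bond and releasing the C2 alkoxide, which is protonated on work-up. The closest known reaction type is the copper-catalysed Grignard opening of terminal epoxides, a standard C(sp3)–C(sp3) fragment coupling. No ring is closed (the oxirane is opened) and no new stereocentre is made: C2 is not a reacting atom and keeps its spatial arrangement, the descriptor changing from S to R only because the new CH2-alkyl ranks below CH2Ar whereas the oxirane CH2 ranked above it. The step needs regioselectivity for the CH2 over the CH carbon of the ring, which the steric difference between a primary and a secondary centre under SN2 conditions secures. It also needs chemoselectivity over bromide opening of the oxirane and over base-induced isomerisation to the cinnamyl-type alcohol, which catalytic copper, low temperature and slow addition of the Grignard should secure; the benzyl ethers are inert.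

**Step 4**
Reactants: 8 (R)-1-[3,5-bis(benzyloxy)phenyl]heptadecan-2-ol
Product: 9 (R)-1-(3,5-dihydroxyphenyl)heptadecan-2-ol
Conditions: H2 (1 atm), 10% Pd/C, EtOAc–EtOH, rt
Reagents that add atoms: none
Why: Catalytic hydrogenolysis of the two benzyl aryl ethers; the homobenzylic secondary alcohol and the resorcinol ring should be inert under these conditions, and the stereocentre is untouched.

**Compound list**
1 | 1,3-bis(benzyloxy)-5-bromobenzene | Brc1cc(OCc2ccccc2)cc(OCc2ccccc2)c1 | starting material
2 | (S)-epichlorohydrin, (S)-2-(chloromethyl)oxirane | ClC[C@@H]1CO1 | starting material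
3 | 3,5-bis(benzyloxy)phenylmagnesium bromide | Br[Mg]c1cc(OCc2ccccc2)cc(OCc2ccccc2)c1 | intermediate (not isolated)
4 | (S)-1-[3,5-bis(benzyloxy)phenyl]-3-chloropropan-2-ol | ClC[C@@H](O)Cc1cc(OCc2ccccc2)cc(OCc2ccccc2)c1 | intermediate
5 | (S)-2-[3,5-bis(benzyloxy)benzyl]oxirane | C1[C@@H](O1)Cc2cc(OCc3ccccc3)cc(OCc3ccccc3)c2 | intermediate
6 | 1-bromotetradecane | CCCCCCCCCCCCCCBr | starting material
7 | tetradecylmagnesium bromide | CCCCCCCCCCCCCC[Mg]Br | intermediate (not isolated)
8 | (R)-1-[3,5-bis(benzyloxy)phenyl]heptadecan-2-ol | CCCCCCCCCCCCCCC[C@@H](O)Cc1cc(OCc2ccccc2)cc(OCc2ccccc2)c1 | intermediate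
9 | (R)-1-(3,5-dihydroxyphenyl)heptadecan-2-ol, 5-[(2R)-2-hydroxyheptadecyl]benzene-1,3-diol | CCCCCCCCCCCCCCC[C@@H](O)Cc1cc(O)cc(O)c1 | target

Total step count: 4
Longest linear sequence: 4 steps (1 → 4 → 5 → 8 → 9)

**Steps most likely to fail**

1. Step 3 (key step). The alkyl transfer may not be clean: bromide from the magnesium salt can open the oxirane to a bromohydrin, the basic reagent can isomerise the benzyl oxirane to an allylic alcohol by deprotonation at the benzylic CH2, and Wurtz homocoupling during Grignard formation can deplete the reagent. The fallback sets out from 5 and comes back at 9. Tetradec-1-yne is deprotonated with n-BuLi in THF at −78 °C to lithium tetradec-1-ynide F1, which in the presence of BF3·OEt2 opens 5 at the same terminal ring carbon (Lewis-acid-promoted acetylide opening, Yamaguchi–Hirao type). This should give (S)-1-[3,5-bis(benzyloxy)phenyl]heptadec-4-yn-2-ol F2, which has the same spatial arrangement as 8; the descriptor is S because the propargylic CH2 outranks CH2Ar. Hydrogenation of this alkynol over Pd/C (H2, EtOAc–EtOH) should saturate the triple bond and cleave both benzyl ethers in one operation, giving 9 directly.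

2. Step 1. Magnesium insertion into the electron-rich aryl bromide may be sluggish, and some direct displacement at the chloromethyl carbon would erode the enantiomeric purity of the epoxide. The fallback sets out from 1 and comes back at 5. Suzuki–Miyaura allylation of 1 with allylboronic acid pinacol ester (Pd(dppf)Cl2, CsF, THF, reflux) should give 1-allyl-3,5-bis(benzyloxy)benzene F3. Epoxidation with mCPBA (CH2Cl2, 0 °C → rt) gives racemic 2-[3,5-bis(benzyloxy)benzyl]oxirane F4. Hydrolytic kinetic resolution (Jacobsen) with (S,S)-(salen)Co(III)OAc and 0.55 equiv H2O should, by the established sense for alkyl-substituted oxiranes, hydrolyse the (R)-enantiomer and leave (S)-epoxide 5, which is separated from the polar diol.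

3. Step 4. Hydrogenolysis may stall at the mono-benzyl ether through catalyst poisoning by traces of copper or halide from step 3, or through poor solubility of the waxy long-chain substrate. The fallback sets out from 8 and comes back at 9, with no new compound. It replaces reductive cleavage by Lewis-acid debenzylation: BCl3 with pentamethylbenzene as benzyl-cation scavenger in CH2Cl2 at −78 °C, then methanol quench. The secondary alcohol is expected to survive as a borate that is hydrolysed on work-up.

**Further compounds**
F1 | step 3 | lithium tetradec-1-ynide | [Li]C#CCCCCCCCCCCCC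
F2 | step 3 | (S)-1-[3,5-bis(benzyloxy)phenyl]heptadec-4-yn-2-ol | CCCCCCCCCCCCC#CC[C@@H](O)Cc1cc(OCc2ccccc2)cc(OCc2ccccc2)c1
F3 | step 1 | 1-allyl-3,5-bis(benzyloxy)benzene | C=CCc1cc(OCc2ccccc2)cc(OCc2ccccc2)c1
F4 | step 1 | rac-2-[3,5-bis(benzyloxy)benzyl]oxirane | C1OC1Cc2cc(OCc3ccccc3)cc(OCc3ccccc3)c2
F0 | step 4 | none | none
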